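## Structural features

The target is a spirocyclic N,O-ketal: one quaternary carbon is at once C3 of an isoindolin-1-one (benzene ring A fused to the five-membered lactam ring B) and the sp3 carbon of a 2H-naphtho[1,8-bc]furan, whose five-membered ether ring C bridges the peri positions C1 and C8 of a naphthalene. This carbon is the only stereocentre, it is (R), and it has no stereogenic neighbour; it carries the ring C oxygen, the lactam nitrogen N2, C3a of ring A and naphthalene C8. Ring A is contiguously trisubstituted (methoxy on C4, the spiro carbon on C3a, the carbonyl carbon C1 on C7a), the naphthalene carries a phenol on C7 (ortho to the spiro junction) and a methyl group on C3, and N2 carries a 2-hydroxyethyl chain. The fragile element is the N-acyl N,O-ketal: acid can ionise the C3–O bond to an N-acyliminium ion, and once the naphthalene C7 phenol is free, base or heat can open the ketal towards an ortho-quinone methide; either event would erase the configuration, and ring C is strained as well. The real difficulty is to assemble the fully substituted C3 between two ortho-substituted arenes (methoxy on one flank, the naphthalene C7 oxygen on the other) and to secure it as one enantiomer without exposing it to ionising conditions. The key step uses the fact that C3a and C7a are neighbours and that C3a lies next to the methoxy-bearing C4: these two carbons are the ends of the triple bond of 3-methoxybenzyne, polarised by the methoxy group, while C1 is an isocyanide carbon and C3 is an imidate carbon already held inside ring C.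

## Logic of the disconnections

**20 to 19.** The two O–CH2Ph bonds are cut, one at the naphthalene C7 oxygen and one at the side-chain oxygen. The phenol beside the spiro junction is what makes the ketal base-labile, so it is unmasked last and under neutral conditions. One protecting group for both hydroxyls means one final operation. The forward step must cleave two benzyl ethers without touching the doubly benzylic C3–O and C3–N bonds.

**19 to 17 (through 18).** The C1=O bond is traced back to a C1=N–C(CH3)3 bond. An amidine at C1 is what an isocyanide delivers, and it is the only strongly basic site the skeleton ever has. The forward step needs hydroxide to attack C1 and the exocyclic nitrogen to leave, in a medium that cannot ionise C3–O.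

**17 to 16.** No skeletal bond is cut; the ion pair is taken apart and the racemate restored. C3 is created without any facial bias, and the amidinium salt is the one stage at which a classical resolution is possible and at which the N2 lone pair is tied up, so that C3 cannot ionise. The forward step needs a crystallisation that discriminates the two diastereomeric salts.

**16 to 11, 12 and 13.** Three bonds are cut: C7a–C1, C3a–C3 and N2–C1. This removes ring B and ring A in one stroke and leaves a flat tricycle, an aryne precursor and a one-carbon unit; the crowded 1,2,3-pattern of ring A never has to be built by a hindered aryl–metal coupling. The forward step needs the aryne to accept the isocyanide carbon at the end remote from the methoxy group, the resulting aryl anion to add to an imidate carbon, and the nitrogen to close on the nitrilium carbon.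

**11 to 7 and 10.** The naphthalene C8–C(imidate) bond and the O–C(imidate) bond are cut. The imidate carbon is again an isocyanide carbon, so ring C reduces to a peri-bromonaphthol and N2 arrives with its side chain already attached. The forward step needs palladium to insert into a C–Br bond flanked on both sides and to form a strained ring by C–O reductive elimination.

**10 to 9 to 8.** The isocyanide carbon is removed by way of the formamide. This leads to a commercial amino ether and needs only a clean dehydration.

**7 to 6 to 5.** The methyl group is traced back to CH2OH and then to CO2CH3, and the naphthol to its acetate. The ester and the acetate are the groups that the benzannulation leaves behind. The forward steps need a hydride reduction that spares the C–Br bond and a deoxygenation that avoids Friedel–Crafts alkylation.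

**5 to 4.** The naphthalene C8–Br bond is cut. At this stage the other ring is deactivated by the ester and the acetoxy group, so the alpha position ortho to the benzyloxy group is the only activated site. The forward step needs monobromination at a peri-hindered carbon.

**4 to 3 to 1 and 2.** The naphthalene C1–C8a bond (the acylation bond) and the C3–C4 double bond (the condensation bond) are cut. This opens the naphthalene to a para-substituted benzaldehyde and a succinate, both commercial. The para substituent makes the two ortho positions equivalent, so the ring closure can give only one regioisomer.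

## Other disconnections considered

**Alternative 1:** Both bonds from C3 to the naphthalene unit are cut (C3–naphthalene C8 and C3–O), so C3 derives from one carbonyl carbon of the phthalimide A2.
- Forward step: fluoride would liberate the 1,2-naphthalyne A3 from the ortho-silyl triflate A4. The carbonyl oxygen of A2 would add to naphthalene C7 and the C8 anion to the carbonyl carbon. The four-membered adduct would open, and the peri oxide on naphthalene C1 would close on C3 to give A1 with the C7 phenol already free.
- In favour: ring B is bought ready-made, no amidine has to be hydrolysed, and one hydrogenolysis would finish the synthesis. The expected attack of a nucleophile on the beta carbon of a 1,2-naphthalyne matches the required connectivity.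
- Against: the carbonyl flanked by the methoxy group is the more hindered and the less electrophilic of the two. An imide oxygen is a weak nucleophile towards arynes, whereas the free peri oxide of A3 is a strong one, so O-arylation and oligomerisation would compete. A4 needs four contiguous substituents on a naphthalene. A1 is neutral, so its racemate could only be separated on a chiral stationary phase.
- Comparison: both plans create C3 from an aryne in one operation and both lack enantiocontrol, where they are equal. On step economy Alternative 1 is the better plan, by about three steps after the key step. On mechanism the chosen plan is safer in its first event (isocyanide addition to an aryne is established) and offers a basic handle for resolution. Its own uncertain event is the addition of the aryl anion to the imidate.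

**Alternative 2:** The nitrogen is formally inserted between C3 and a carboxamide carbon, so C3–N2 and N2–C1 are the bonds made.
- Forward step: Hofmann rearrangement of the amide acid A6 (PhI(OAc)2 or NaOBr) would move C3 from carbon to nitrogen with retention. The ortho carboxylic acid would add to the isocyanate, and loss of CO2 from the mixed anhydride would give the N-unsubstituted lactam A5. N-alkylation and deprotection would follow.
- In favour: the stereocentre of A6 bears three carbons and one oxygen and cannot ionise. It could be resolved early as a carboxylic acid salt, and a stereoretentive 1,2-shift would hand the configuration on faithfully. On stereochemical security this is the better plan.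
- Against: A6 contains the same congested quaternary carbon plus two differentiated carboxyl functions, so the hard C–C bond is only postponed. The oxidant meets an electron-rich naphthyl ether. The late N-alkylation of A5 needs a lactam anion that can expel the naphthoxide and so open ring C.
- Comparison: structurally it shifts the problem from ring B to the quaternary carbon. Mechanistically each step is known chemistry, which is an advantage over the chosen key step. On step economy it is clearly longer than the chosen plan.

**Alternative 3:** Only C3–N2 is cut.
- Forward step: oxidation of the racemic naphthofuranol A8 (Ag2O or DDQ) would give the ortho-quinone methide A9. A chiral phosphoric acid would direct the addition of the secondary amide nitrogen to C3 and give A7. Desilylation would complete the synthesis.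
- In favour: both enantiomers of A8 converge on one planar intermediate, the configuration would be set by a catalyst, and no half of the material is discarded. On enantiocontrol and material economy this is the better plan, and its endgame is one step.
- Against: A9 has an exocyclic double bond at the bridging carbon of a strained tricycle, and its formation from an electron-rich naphthol competes with other oxidation modes. A secondary amide nitrogen is a weak nucleophile for a tetrasubstituted centre. A7 is itself an ortho-hydroxy N,O-ketal that the acid catalyst could return to A9, so the selectivity would hold only if closure is irreversible. A8 still needs the hindered C3–C3a bond.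
- Comparison: structurally it builds ring B last, as the chosen plan does. Mechanistically it rests on a sensitive intermediate where the chosen plan rests on an untested electrophile, so the risk is of similar size. In step count after the key step it is shorter, but the route to A8 is not.

Key step: step 9

**Remarks and assumptions**

- Numbering: the discussion uses lactam numbering (C1 carbonyl, N2, C3 spiro, C3a, C4 methoxy, C7a) and ordinary naphthalene numbering (O on C1, methyl on C3, oxygen on C7, C8 bonded to C3). Compound names use the systematic spiro and fused-ring locants.
- On the naphtho[1,8-bc]furan skeleton (O1, C2, C2a, C3 to C8, C8a, C8b) the oxygen substituent of 11 stands on C3 and the methyl group on C7, so 11 is named as a 3-benzyloxy-7-methyl compound.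
- A free 7-alkoxy-3-methyl-1-naphthol would be brominated at naphthalene C2 or C4 under the direction of the hydroxyl group; the bromine is therefore introduced on 4, before the naphthol is unmasked.
- The side-chain oxygen is carried as a benzyl ether, not a silyl ether: it is inert to fluoride (step 9) and hot alkali (step 11) and falls together with the aryl benzyl ether in step 12.
- Descriptors were derived by hand from the CIP rules; the SMILES strings are definitive. The target and 19 are (R). In the benzyl-protected amidines 17 and 18 the same spatial arrangement is formally (S), because there the naphthyl branch outranks ring A.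
- The 10-camphorsulfonic acid of step 10 is used as the enantiomer whose less soluble salt contains the (S)-amidinium ion.
- Compounds 1, 2, 8, 12 and 13 are taken as commercial.

## Route

Step 1
Reactants: 1 4-(benzyloxy)benzaldehyde; 2 dimethyl succinate
Product: 3 (E)-4-[4-(benzyloxy)phenyl]-3-(methoxycarbonyl)but-3-enoic acid
Conditions: NaOMe, MeOH, reflux; then aq. HCl
Reagents that add atoms: none
Why: Stobbe condensation: aldol addition of the succinate enolate, lactonisation and irreversible E1cB opening give the half-ester as its carboxylate, with the aryl group cis to the CH2CO2H arm as the later ring closure requires.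

Step 2
Reactants: 3 (E)-4-[4-(benzyloxy)phenyl]-3-(methoxycarbonyl)but-3-enoic acid
Product: 4 methyl 4-acetoxy-6-(benzyloxy)-2-naphthoate
Conditions: Ac2O, NaOAc, 140 °C
Reagents that add atoms: acetic anhydride, CC(=O)OC(C)=O
Why: Classical benzannulation of a Stobbe half-ester: the mixed anhydride acylates the arene intramolecularly (Friedel–Crafts acylation), the ketone enolises to the naphthol and this is acetylated in the flask. The para-substituted ring has two equivalent ortho positions, so only one regioisomer can form.

Step 3
Reactants: 4 methyl 4-acetoxy-6-(benzyloxy)-2-naphthoate
Product: 5 methyl 4-acetoxy-6-(benzyloxy)-5-bromo-2-naphthoate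
Conditions: NBS, MeCN, 0 °C to rt
Reagents that add atoms: N-bromosuccinimide, O=C1CCC(=O)N1Br
Why: Electrophilic aromatic bromination; the benzyloxy ring is the only activated ring (the other bears the ester and the acetoxy group), and the alpha position ortho to the alkoxy group is the kinetic site of a 2-alkoxynaphthalene.

Step 4
Reactants: 5 methyl 4-acetoxy-6-(benzyloxy)-5-bromo-2-naphthoate
Product: 6 7-(benzyloxy)-8-bromo-3-(hydroxymethyl)naphthalen-1-ol
Conditions: i-Bu2AlH (5 equiv), CH2Cl2, −78 to 0 °C; aq. potassium sodium tartrate
Reagents that add atoms: none
Why: Hydride reduction: i-Bu2AlH takes the methyl ester to the primary alcohol and cleaves the aryl acetate in the same operation, and it does not attack the aryl bromide or the benzyl ether.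

Step 5
Reactants: 6 7-(benzyloxy)-8-bromo-3-(hydroxymethyl)naphthalen-1-ol
Product: 7 7-(benzyloxy)-8-bromo-3-methylnaphthalen-1-ol
Conditions: Et3SiH (5 equiv), CF3CO2H, CH2Cl2, 0 °C, slow addition of 6
Reagents that add atoms: none
Why: Ionic hydrogenation: acid ionises the benzylic alcohol to a naphthylmethyl cation that the benzyloxy group stabilises across the ring system (2,6-type conjugation), and the silane delivers hydride. Excess silane and dilution are meant to suppress self-alkylation.

Step 6
Reactants: 8 2-(benzyloxy)ethan-1-amine
Product: 9 N-[2-(benzyloxy)ethyl]formamide
Conditions: HCO2Et, reflux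
Reagents that add atoms: ethyl formate, CCOC=O
Why: N-formylation of a primary amine by aminolysis of a formate ester.

Step 7
Reactants: 9 N-[2-(benzyloxy)ethyl]formamide
Product: 10 2-(benzyloxy)ethyl isocyanide
Conditions: POCl3, Et3N, CH2Cl2, −10 °C
Reagents that add atoms: none
Why: Dehydration of an N-monosubstituted formamide to the isocyanide (Ugi procedure); the benzyl ether is inert.

Step 8
Reactants: 7 7-(benzyloxy)-8-bromo-3-methylnaphthalen-1-ol; 10 2-(benzyloxy)ethyl isocyanide
Product: 11 3-(benzyloxy)-N-[2-(benzyloxy)ethyl]-7-methyl-2H-naphtho[1,8-bc]furan-2-imine
Conditions: Pd(OAc)2 (5 mol%), DPEphos, Cs2CO3, toluene, 100 °C, slow addition of 10; chromatography on Et3N-deactivated silica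
Reagents that add atoms: none
Why: Palladium-catalysed imidoylative cyclisation: the C–Br bond adds to zerovalent palladium (formed in the flask from Pd(OAc)2), the isocyanide undergoes 1,1-insertion, and C–O reductive elimination with the peri naphthoxide closes ring C. This is the intramolecular counterpart of the aryl halide, isocyanide and alkoxide coupling to imidates; slow addition of 10 limits multiple insertion.

Step 9
Reactants: 11 3-(benzyloxy)-N-[2-(benzyloxy)ethyl]-7-methyl-2H-naphtho[1,8-bc]furan-2-imine; 12 3-methoxy-2-(trimethylsilyl)phenyl trifluoromethanesulfonate; 13 tert-butyl isocyanide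
Product: 16 (±)-3'-(benzyloxy)-2-[2-(benzyloxy)ethyl]-N-tert-butyl-7-methoxy-7'-methyl-2'H-spiro[isoindoline-1,2'-naphtho[1,8-bc]furan]-3-imine, via 3-methoxybenzyne 14 (not isolated), via nitrilium aryl-anion zwitterion 15 (not isolated)
Conditions: KF, 18-crown-6, THF, 0 °C to rt; 12 (1.5 equiv) and 13 (2.5 equiv) relative to 11
Reagents that add atoms: none
Why: Proposed new method: fluoride removes the silyl group of 12 and loss of triflate gives aryne 14; the carbon of 13 adds to the aryne carbon remote from the methoxy group, so that the negative charge of zwitterion 15 sits on the carbon flanked by OMe, where induction stabilises it. This aryl anion attacks the imidate carbon of 11 perpendicular to the flat tricycle, a carbon made electrophilic by its aryloxy substituent and by the relief of peri-ring strain on rehybridisation, and so forms C3a–C3. The nitrogen that becomes anionic closes on the nitrilium carbon in a 5-exo-dig mode (N2–C1) and completes ring B as the N-tert-butyl amidine; if the tetrahedral adduct first expels the naphthoxide, the ketimine nitrogen still captures the nitrilium carbon and the naphthoxide re-closes ring C by 5-exo-trig addition to the iminium carbon, so both paths lead to 16. The closest known reaction type is the three-component coupling of arynes, isocyanides and aldehydes or N-sulfonyl imines to iminoisobenzofurans and iminoisoindolines; an unactivated cyclic N-alkyl imidate has not been used as the third partner. The new stereocentre C3 arises by attack on either enantiotopic face of the planar imidate with no controlling element, so 16 forms as the racemate and is resolved in step 10. Regioselectivity is secured by the methoxy group next to the triple bond, and the order of events by the far higher nucleophilicity of the isocyanide carbon towards the aryne compared with the imidate nitrogen, supported by the excess of 13.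

Step 10
Reactants: 16 (±)-3'-(benzyloxy)-2-[2-(benzyloxy)ethyl]-N-tert-butyl-7-methoxy-7'-methyl-2'H-spiro[isoindoline-1,2'-naphtho[1,8-bc]furan]-3-imine
Product: 17 (S)-N-tert-butyl-spiro amidinium camphor-10-sulfonate (1:1 salt of the target-configured enantiomer of 16)
Conditions: 10-camphorsulfonic acid (1 equiv, enantiomer chosen to deposit the (S)-amidinium salt), EtOAc–i-PrOH, crystallise; recrystallise until a free-based sample is enantiomerically uniform by chiral HPLC
Reagents that add atoms: 10-camphorsulfonic acid, CC1(C2CCC1(C(=O)C2)CS(=O)(=O)O)C
Why: Classical resolution by crystallisation of diastereomeric salts: the trisubstituted amidine is a strong base and should form a crystalline 1:1 sulfonate. As the amidinium ion the N2 lone pair is tied up, so the N,O-ketal carbon cannot ionise during the crystallisations.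

Step 11
Reactants: 17 (S)-N-tert-butyl-spiro amidinium camphor-10-sulfonate
Product: 19 (R)-3'-(benzyloxy)-2-[2-(benzyloxy)ethyl]-7-methoxy-7'-methyl-2'H-spiro[isoindoline-1,2'-naphtho[1,8-bc]furan]-3-one, via free (S)-amidine 18 (not isolated)
Conditions: KOH (aq. 2 M), EtOH, 80 °C
Reagents that add atoms: water, O
Why: Amidine hydrolysis: base releases 18, hydroxide adds to C1, and the tetrahedral intermediate expels the more basic exocyclic nitrogen as tert-butylamine, which keeps the five-membered ring as the lactam. The alkaline medium leaves the benzyl ethers and the N-acyl N,O-ketal of the product (which ionises only under acid) untouched, so C3 is not affected; the change of descriptor from (S) to (R) is formal only.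

Step 12
Reactants: 19 (R)-3'-(benzyloxy)-2-[2-(benzyloxy)ethyl]-7-methoxy-7'-methyl-2'H-spiro[isoindoline-1,2'-naphtho[1,8-bc]furan]-3-one
Product: 20 (R)-3'-hydroxy-2-(2-hydroxyethyl)-7-methoxy-7'-methyl-2'H-spiro[isoindoline-1,2'-naphtho[1,8-bc]furan]-3-one (target)
Conditions: H2 (1 atm), 10% Pd/C, EtOAc–EtOH, rt
Reagents that add atoms: none
Why: Catalytic hydrogenolysis cleaves the aryl and the alkyl benzyl ether in one operation under neutral conditions; the hindered quaternary C3–O and C3–N bonds and the methyl ether should not be cleaved. Neutrality avoids opening of the freed ortho-hydroxy N,O-ketal, so the (R) centre is carried through unchanged.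

## Compound list

1 | 4-(benzyloxy)benzaldehyde | O=Cc1ccc(OCc2ccccc2)cc1 | starting material
2 | dimethyl succinate | COC(=O)CCC(=O)OC | starting material
3 | (E)-4-[4-(benzyloxy)phenyl]-3-(methoxycarbonyl)but-3-enoic acid | COC(=O)/C(CC(=O)O)=C/c1ccc(OCc2ccccc2)cc1 | intermediate
4 | methyl 4-acetoxy-6-(benzyloxy)-2-naphthoate | COC(=O)c1cc(OC(C)=O)c2cc(OCc3ccccc3)ccc2c1 | intermediate
5 | methyl 4-acetoxy-6-(benzyloxy)-5-bromo-2-naphthoate | COC(=O)c1cc(OC(C)=O)c2c(Br)c(OCc3ccccc3)ccc2c1 | intermediate
6 | 7-(benzyloxy)-8-bromo-3-(hydroxymethyl)naphthalen-1-ol | OCc1cc(O)c2c(Br)c(OCc3ccccc3)ccc2c1 | intermediate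
7 | 7-(benzyloxy)-8-bromo-3-methylnaphthalen-1-ol | Cc1cc(O)c2c(Br)c(OCc3ccccc3)ccc2c1 | intermediate
8 | 2-(benzyloxy)ethan-1-amine | NCCOCc1ccccc1 | starting material
9 | N-[2-(benzyloxy)ethyl]formamide | O=CNCCOCc1ccccc1 | intermediate
10 | 2-(benzyloxy)ethyl isocyanide | [C-]#[N+]CCOCc1ccccc1 | intermediate
11 | 3-(benzyloxy)-N-[2-(benzyloxy)ethyl]-7-methyl-2H-naphtho[1,8-bc]furan-2-imine (cyclic imidate, C=N geometry not specified) | Cc1cc2ccc(OCc3ccccc3)c3c2c(c1)OC3=NCCOCc1ccccc1 | intermediate
12 | 3-methoxy-2-(trimethylsilyl)phenyl trifluoromethanesulfonate | COc1cccc(OS(=O)(=O)C(F)(F)F)c1[Si](C)(C)C | starting material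
13 | tert-butyl isocyanide | [C-]#[N+]C(C)(C)C | starting material
14 | 3-methoxybenzyne (1-methoxy-2,3-didehydrobenzene) | COC1=CC=CC#C1 | intermediate (not isolated)
15 | 2-(N-tert-butylnitrilio)-6-methoxyphenyl anion (zwitterion) | COc1cccc(C#[N+]C(C)(C)C)[c-]1 | intermediate (not isolated)
16 | (±)-3'-(benzyloxy)-2-[2-(benzyloxy)ethyl]-N-tert-butyl-7-methoxy-7'-methyl-2'H-spiro[isoindoline-1,2'-naphtho[1,8-bc]furan]-3-imine (racemate) | COc1cccc2c1C1(Oc3cc(C)cc4ccc(OCc5ccccc5)c1c34)N(CCOCc1ccccc1)C2=NC(C)(C)C | intermediate
17 | (S)-amidinium camphor-10-sulfonate of the target-configured enantiomer of 16 (camphor stereochemistry not shown here or in step 10) | COc1cccc2c1[C@@]1(Oc3cc(C)cc4ccc(OCc5ccccc5)c1c34)N(CCOCc3ccccc3)C2=[NH+]C(C)(C)C.CC1(C2CCC1(C(=O)C2)CS(=O)(=O)[O-])C | intermediate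
18 | (S)-3'-(benzyloxy)-2-[2-(benzyloxy)ethyl]-N-tert-butyl-7-methoxy-7'-methyl-2'H-spiro[isoindoline-1,2'-naphtho[1,8-bc]furan]-3-imine | COc1cccc2c1[C@@]1(Oc3cc(C)cc4ccc(OCc5ccccc5)c1c34)N(CCOCc3ccccc3)C2=NC(C)(C)C | intermediate (not isolated)
19 | (R)-3'-(benzyloxy)-2-[2-(benzyloxy)ethyl]-7-methoxy-7'-methyl-2'H-spiro[isoindoline-1,2'-naphtho[1,8-bc]furan]-3-one | COc1cccc2c1[C@@]1(Oc3cc(C)cc4ccc(OCc5ccccc5)c1c34)N(CCOCc3ccccc3)C2=O | intermediate
20 | (R)-3'-hydroxy-2-(2-hydroxyethyl)-7-methoxy-7'-methyl-2'H-spiro[isoindoline-1,2'-naphtho[1,8-bc]furan]-3-one | COc1cccc2c1[C@@]1(Oc3cc(C)cc4ccc(O)c1c34)N(CCO)C2=O | target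

## Step count and least certain steps

Total step count: 12. Longest linear sequence: 10 steps (steps 1 to 5 and 8 to 12); the two-step branch to 10 (steps 6 and 7) joins at step 8.

**Step 9 (key step, proposed new method).**
- What may go wrong: the aryl anion of 15 may be quenched by proton transfer (from the medium or from the N–CH2 group of 11), or may add to a second molecule of 13 or 14, faster than it adds to the imidate carbon, because the imidate nitrogen carries no electron-withdrawing group. N-arylation of the imidate nitrogen by 14 may also compete.
- Fallback (known chemistry), from 7 back to 19: bromine–lithium exchange on 7 (n-BuLi, 2.2 equiv, THF, −78 °C), carboxylation with CO2 and acidification give the peri lactone 3-(benzyloxy)-7-methyl-2H-naphtho[1,8-bc]furan-2-one F1. Amine 8 is acylated with 3-methoxybenzoyl chloride (Et3N, CH2Cl2) to N-[2-(benzyloxy)ethyl]-3-methoxybenzamide F2. Directed ortho-metalation of F2 (s-BuLi, 2.2 equiv, TMEDA, THF, −78 °C) occurs at the carbon between the methoxy and the amide group, and the dianion adds to F1 to give the hydroxy lactam 2-[2-(benzyloxy)ethyl]-3-[2-(benzyloxy)-8-hydroxy-6-methylnaphthalen-1-yl]-3-hydroxy-4-methoxyisoindolin-1-one F3. Brief treatment with CF3CO2H in CH2Cl2 at 0 °C closes ring C through the N-acyliminium ion to the racemic lactam (±)-3'-(benzyloxy)-2-[2-(benzyloxy)ethyl]-7-methoxy-7'-methyl-2'H-spiro[isoindoline-1,2'-naphtho[1,8-bc]furan]-3-one F4. Preparative chromatography on a chiral stationary phase returns the route at 19; steps 10 and 11 are then not needed.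

**Step 11.**
- What may go wrong: slow attack of hydroxide at the amidine carbon shielded by the tert-butyl group, and at the temperature then needed, erosion of configuration by reversible heterolysis of the C3–O bond of the free amidine (the N2 lone pair is not tied up in 18) or opening of ring C.
- Fallback, from 18 back to 19: 18 is set free from 17 with cold aq. NaHCO3 and acylated on the exocyclic nitrogen with methyl chloroformate (CH2Cl2, 0 °C) to the N-methoxycarbonyl amidinium chloride F5, in which N2 is again engaged. Cold aq. NaHCO3 then adds water at C1 and expels methyl tert-butylcarbamate, giving 19 without heat and without strong acid or base.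

**Step 8.**
- What may go wrong: deactivation of the catalyst by multiple coordination or insertion of the primary isocyanide, slow oxidative addition at a bromide flanked by the benzyloxy group and the peri oxide, and hydrolytic loss of the strained imidate during isolation.
- Fallback, from 7 back to 11: aminocarbonylation of 7 with 8 (Pd(OAc)2, Xantphos, CO 1 atm, Et3N, toluene, 90 °C) gives 2-(benzyloxy)-N-[2-(benzyloxy)ethyl]-8-hydroxy-6-methyl-1-naphthamide F6. Amide activation (Tf2O, 2-fluoropyridine, CH2Cl2, −78 to 0 °C) with capture by the peri hydroxyl closes ring C to 11.

**Step 10.**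
- What may go wrong: failure of the salt to crystallise, or co-crystallisation of both diastereomeric salts as a solid solution, so that no enrichment is reached.
- Fallback, from 16 back to 18: the racemate is separated by preparative supercritical-fluid chromatography on a polysaccharide chiral stationary phase, and step 11 is run on the free base 18. No new compound is made.

**Step 5.**
- What may go wrong: Friedel–Crafts self-alkylation of the electron-rich naphthol by the benzylic cation before hydride transfer, and acid-promoted loss of the peri bromine.
- Fallback, from 6 back to 7: Appel bromination (CBr4, PPh3, CH2Cl2, 0 °C) converts only the benzylic alcohol, giving 7-(benzyloxy)-8-bromo-3-(bromomethyl)naphthalen-1-ol F7. Displacement with hydride (LiBHEt3, 2.5 equiv, THF, 0 °C) gives 7 without passing through a cation.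

## Further compounds

F1 | step 9 | 3-(benzyloxy)-7-methyl-2H-naphtho[1,8-bc]furan-2-one | Cc1cc2ccc(OCc3ccccc3)c3c2c(c1)OC3=O
F2 | step 9 | N-[2-(benzyloxy)ethyl]-3-methoxybenzamide | COc1cccc(C(=O)NCCOCc2ccccc2)c1
F3 | step 9 | 2-[2-(benzyloxy)ethyl]-3-[2-(benzyloxy)-8-hydroxy-6-methylnaphthalen-1-yl]-3-hydroxy-4-methoxyisoindolin-1-one (racemic) | COc1cccc2c1C(O)(c1c(OCc3ccccc3)ccc3cc(C)cc(O)c13)N(CCOCc1ccccc1)C2=O
F4 | step 9 | (±)-3'-(benzyloxy)-2-[2-(benzyloxy)ethyl]-7-methoxy-7'-methyl-2'H-spiro[isoindoline-1,2'-naphtho[1,8-bc]furan]-3-one (racemate of 19) | COc1cccc2c1C1(Oc3cc(C)cc4ccc(OCc5ccccc5)c1c34)N(CCOCc1ccccc1)C2=O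
F5 | step 11 | (S)-N-tert-butyl-N-(methoxycarbonyl) spiro amidinium chloride derived from 18 | COc1cccc2c1[C@@]1(Oc3cc(C)cc4ccc(OCc5ccccc5)c1c34)N(CCOCc3ccccc3)C2=[N+](C(=O)OC)C(C)(C)C.[Cl-]
F6 | step 8 | 2-(benzyloxy)-N-[2-(benzyloxy)ethyl]-8-hydroxy-6-methyl-1-naphthamide | Cc1cc(O)c2c(C(=O)NCCOCc3ccccc3)c(OCc3ccccc3)ccc2c1
F0 | step 10 | none | none
F7 | step 5 | 7-(benzyloxy)-8-bromo-3-(bromomethyl)naphthalen-1-ol | BrCc1cc(O)c2c(Br)c(OCc3ccccc3)ccc2c1
A1 | alternative 1 | (R)-2-[2-(benzyloxy)ethyl]-3'-hydroxy-7-methoxy-7'-methyl-2'H-spiro[isoindoline-1,2'-naphtho[1,8-bc]furan]-3-one | COc1cccc2c1[C@@]1(Oc3cc(C)cc4ccc(O)c1c34)N(CCOCc3ccccc3)C2=O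
A2 | alternative 1 | N-[2-(benzyloxy)ethyl]-3-methoxyphthalimide | COc1cccc2c1C(=O)N(CCOCc1ccccc1)C2=O
A3 | alternative 1 | 8-hydroxy-6-methyl-1,2-didehydronaphthalene (1,2-naphthalyne) | CC1=CC2=C(C(O)=C1)C#CC=C2
A4 | alternative 1 | 8-hydroxy-6-methyl-1-(trimethylsilyl)naphthalen-2-yl trifluoromethanesulfonate | Cc1cc(O)c2c([Si](C)(C)C)c(OS(=O)(=O)C(F)(F)F)ccc2c1
A5 | alternative 2 | (R)-3'-(benzyloxy)-7-methoxy-7'-methyl-2'H-spiro[isoindoline-1,2'-naphtho[1,8-bc]furan]-3-one | COc1cccc2c1[C@@]1(Oc3cc(C)cc4ccc(OCc5ccccc5)c1c34)NC2=O
A6 | alternative 2 | (R)-2-[3-(benzyloxy)-2-carbamoyl-7-methyl-2H-naphtho[1,8-bc]furan-2-yl]-3-methoxybenzoic acid | COc1cccc(C(=O)O)c1[C@@]1(Oc2cc(C)cc3ccc(OCc4ccccc4)c1c23)C(N)=O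
A7 | alternative 3 | (R)-2-[2-(tert-butyldimethylsilyloxy)ethyl]-3'-hydroxy-7-methoxy-7'-methyl-2'H-spiro[isoindoline-1,2'-naphtho[1,8-bc]furan]-3-one | COc1cccc2c1[C@@]1(Oc3cc(C)cc4ccc(O)c1c34)N(CCO[Si](C)(C)C(C)(C)C)C2=O
A8 | alternative 3 | (±)-N-[2-(tert-butyldimethylsilyloxy)ethyl]-2-(3-hydroxy-7-methyl-2H-naphtho[1,8-bc]furan-2-yl)-3-methoxybenzamide | COc1cccc(C(=O)NCCO[Si](C)(C)C(C)(C)C)c1C1Oc2cc(C)cc3ccc(O)c1c23
A9 | alternative 3 | ortho-quinone methide from A8 (2-aryl-7-methyl-naphtho[1,8-bc]furan-3-one) | COc1cccc(C(=O)NCCO[Si](C)(C)C(C)(C)C)c1C1=C2C(=O)C=CC3=CC(C)=CC(O1)=C23
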